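Early times first: at its first reading, 15.0 min, Tuesday's flask already shows product at 54.7% and substrate at 39.6%, by 40.0 min product reads 60.3% with substrate at 38.6%, and the later readings show no drift beyond their scatter.

| setting | Tuesday's | Saturday's | flask |
|---|---|---|---|
| substrate | 0.25 M | 0.25 M | 0.25 M |
| partner | 0.15 M | 0.22 M | 0.150 M |
| temperature | 40 °C | 25 °C | 40 °C |
| remark | the very flask that is asked about, followed so far | run made earlier |  |
| time |  |  | 6.0 h |

- Tuesday's (time / min: product / %, substrate / %): 15.0: 54.7, 39.6; 40.0: 60.3, 38.6; 80.0: 59.3, 41.3; 120: 61.2, 38.9; 180: 60.3, 39.8; 240: 58.8, 41.2; 300: 59.4, 39.7
- Saturday's (time / min: product / %, substrate / %): 2.00: 2.4, 57.9; 5.00: 7.3, 37.4; 10.0: 13.4, 24.2; 12.0: 17.3, 23.0; 20.0: 29.9, 16.5; 25.0: 37.7, 15.2; 30.0: 44.0, 14.3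

(standard deviation of a reading: 1 percentage point)

- green: at 6.0 h take out 90% of the by-product then present, then wait 3.0 h
- blue: change nothing and wait 3.0 h more
- amber: at 6.0 h add partner, 100% of the amount charged, then wait 3.0 h
- violet: at 6.0 h raise the temperature by 10 K, then wait 3.0 h

- product, in percent of the substrate first charged, at 6.0 h
- the remedy with the largest gain of product, or "none" below 2 percentage points (green / blue / amber / violet / none)
- product present, in percent of the substrate first charged, after blue
- product present, in percent of the substrate first charged, after violet

- additions leave the volume as it is

What stops the flask? I suppose that substrate and partner are consumed one to one, so that in fractions of the charge the rate goes as the substrate fraction left times the ceiling minus the fraction reacted; integrated in closed form, this climbs to the ceiling and stays there, and the partner ceiling, the partner charge over the substrate charge, is 60.0%.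

Is that more than numerology? Saturday's run is a separate test, since its ceiling of 88.0% puts the substrate floor at 12.0%, and its last substrate reading, 14.3%, is still falling and is higher than that floor.

But Saturday's substrate and product sum to 58.3% at 30.0 min, so doesn't an unseen intermediate spoil the reckoning? It would at an early look, but in Tuesday's flask the sum rises from 94.3% at 15.0 min to 98.9% at 40.0 min, within the scatter of the charge, so by 6.0 h I commit to 60.0% of product.

And the remedies? A ceiling reckoned from two charges has neither temperature nor by-product in it, so I expect nothing from blue, green or violet. Amber lifts the ceiling to 120%, above the substrate charged, so product can gain 40 percentage points.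

The forecast, from the same runs, gives 60% now, 60% after blue, 60% after violet and amber as best, holding that “the plateau looks like the partner running out, not a slow reaction, an equilibrium or a dying catalyst”.

The flask gives 60.0% now, 60.0% after blue and 60.0% after violet, and amber is best, gaining 40 points where green gains 0 points.

    intermediate → product (k = 0.180 min⁻¹, Ea = 95.0 kJ mol⁻¹)
    substrate + partner → intermediate + by-product (k = 4.80 L mol⁻¹ min⁻¹, Ea = 52.0 kJ mol⁻¹)
    (constants at 40 °C)

Partner is the limiting reagent of this flask: at 360 min it has 0% of its charge free beside 40.0% of the substrate, and the run with that shortage taken away gives 100% of product against 60.0%, so the 40 points is due to the running short of partner. The product of this flask stands at the ceiling of 60.0%, and partner at 0.138 M or 0.163 M moves it by 5 points.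

With 0.060 M of partner in the same flask, the ceiling is 24.0%. The computed flask gives 24.0% of product, with 76.0% of the substrate left.

All runs are calculated from invented constants, and the scatter is random.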